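| setting | Monday's | Wednesday's | noon | spring | autumn |
|---|---|---|---|---|---|
| substrate | 0.33 M | 0.89 M | 0.50 M | 0.80 M | 1.2 M |
| gas phase | 33 mM (held) | 33 mM (held) | 33 mM (held) | 33 mM (held) | 33 mM (held) |
| remark | run made earlier | run made earlier |  |  |  |
| time |  |  | 30 min | 30 min | 30 min |

- Monday's (time / min: target / %, isomer of the product / %): 2.50: 33.7, 2.0; 4.00: 44.0, 4.7; 6.00: 54.6, 6.9; 10.0: 63.5, 9.7; 20.0: 68.5, 12.3; 30.0: 68.5, 11.0
- Wednesday's (time / min: target / %, isomer of the product / %): 5.00: 46.0, 3.8; 10.0: 62.2, 10.0; 15.0: 65.3, 10.6; 20.0: 66.2, 9.6; 25.0: 66.0, 9.9; 30.0: 67.9, 9.0

(each reading ± 1 percentage point)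

- at the start none of the gas is dissolved
- candidate steps: target <-> isomer of the product; gas phase <-> dissolved gas; substrate + dissolved gas <-> target; target -> over-reaction product
- the share counts what is present at the end, not what went on to other products
- "hardly changes" means that all values lie within two and a half points (for a concentration: within two and a half percent of the largest)

1. share of target in all that became target or isomer of the product for noon, spring, autumn, in this order
2. the course of these numbers from the first flask to the last (falls all the way / hardly changes / falls, then rises / rises, then falls / rises all the way)

At early times the isomer trailed the target: in Monday's run [isomer]/[target] stood at 0.0593 after 2.50 min and at 0.126 after 6.00 min, so the ratio was still moving while target formed. But in Wednesday's run it no longer rose after 15.0 min, and the candidate step target <-> isomer says what such a stop means: the forward rate goes with [target], the back rate with [isomer], and when I set one rate over the other and asked for unity, time, the rate constant and the charge dropped out, leaving a fixed ratio, the mark of thermodynamic control.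

So I pooled the late readings, Monday's from 20.0 min and Wednesday's from 20.0 min, and 0.154 is the late ratio [isomer]/[target], a reading that carries the scatter of 1 percentage point on each value. Monday's readings alone gave 0.170 and Wednesday's 0.142, a gap I took for scatter. The sum of target and isomer stopped short of the charge, at 79.5% in Monday's last reading, but the share asks how that sum divides, not how large it is, so I reckoned it as 1/(1 + ratio), which is 86.7%. Noon at 0.50 M and spring at 0.80 M lie between the two runs, while autumn at 1.2 M goes beyond Wednesday's charge, a stretch I accepted, and I committed to that one figure for each flask.

The forecast printed a row of 86.3%, 86.6% and 87% where I hold one figure, and said the course hardly changes, on an equilibrium constant that “does not depend on concentration”.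

The flasks gave 86.9%, 86.9% and 86.9%, so the course hardly changes.

    target ⇌ isomer of the product (K = 0.151, k = 0.131 min⁻¹)
    gas phase ⇌ dissolved gas, rate k2*(csat - [dissolved gas]) (kL = 13.2 min⁻¹)
    substrate + dissolved gas ⇌ target (K = 93.0 M⁻¹, k = 7.07 M⁻¹ min⁻¹)
    target → over-reaction product (k = 2.36 × 10⁻⁵ min⁻¹)

At noon the half-life of target by its forward passing into isomer alone, the way back not counted, was 5.3 min, short against the 30 min of the run. The late ratio 0.154 times the 67.6% of target in the autumn flask at 30.0 min gives 10.4% of isomer against the 10.2% that flask held.

The earlier runs and the new flask were generated by integration on assumed constants.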